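**Plan**

Numbering used: hydrindane C1(H2)–C2(OH)–C3(side chain)–C3a(H)–C4(Me,OH)–C5–C6–C7(Br)–C7a(Me); carbinol carbon C1'; bromocyclohexanol (ring A) C1''–C6''.
Cuts, last to first: both C–Br bonds (from ketones), C5''–C6'' of ring A (epoxide opened by a ketone enolate), C3–C1' (aldol), the C2–C3 alkene precursor (ring-closing metathesis), then together C3–C3a and C1–C7a, the two bonds that flank the ring fusion.
Enabling feature: in the six-membered ring the tertiary C4–OH is cis to the C3a–C3 bond and C7 can be a ketone next to quaternary C7a, so C7a=C3a is the enone bond of (R)-4-hydroxy-2,4-dimethylcyclohex-2-enone. Because C7a–Me and C3a–H are trans, the two carbons must add anti, by alkoxide-directed conjugate addition and enolate alkylation, not by a suprafacial one-reagent annulation.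
Forward order: cyclohexenone from (R)-linalool (metathesis), double C–C bond formation, cyclopentene closure as a silyl enol ether, aldol with an achiral enal, ring A closure, bromides.
Stereochemistry: the single stereocenter of (R)-linalool (C4) sets C3a and C7a in the key step; these relay to C3/C1' (aldol), C2 (chelation-controlled reduction), C1'' (hydroxyl-directed epoxidation) and C7/C4'' (hydrogen atom transfer to the alkenyl bromides).

Key step: step 6

Assumption: (R)-(−)-linalool is used enantiopure; commercial material of lower enantiomeric purity would be upgraded first.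

**Route**

Step 1
Reactants: 1 (R)-linalool
Product: 2 (3R)-5-(3,3-dimethyloxiran-2-yl)-3-methylpent-1-en-3-ol (epoxide epimers)
Conditions: mCPBA (1.05 equiv), NaHCO3, CH2Cl2, 0 °C
Reagents that add atoms: 3-chloroperoxybenzoic acid, OOC(=O)c1cccc(Cl)c1
Why: Prilezhaev epoxidation should take the electron-rich trisubstituted alkene in preference to the vinyl group, and the configuration of the new epoxide carbon is irrelevant because that carbon becomes the ring ketone in step 4.

Step 2
Reactants: 2 (3R)-5-(3,3-dimethyloxiran-2-yl)-3-methylpent-1-en-3-ol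
Product: 3 (6R)-2,6-dimethylocta-1,7-diene-3,6-diol (C3 epimers)
Conditions: LiN(iPr)2 (3 equiv), Et2O, 0 °C to rt; then H2O
Reagents that add atoms: none
Why: Base-induced isomerization of an epoxide to an allylic alcohol (syn β-elimination at the less hindered methyl group) should give the isopropenyl carbinol without touching the tertiary stereocenter.

Step 3
Reactants: 3 (6R)-2,6-dimethylocta-1,7-diene-3,6-diol
Product: 4 (4R)-2,4-dimethylcyclohex-2-ene-1,4-diol (C1 epimers)
Conditions: second-generation Grubbs catalyst RuCl2(=CHPh)(PCy3)(H2IMes) (3 mol%), CH2Cl2, 40 °C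
Reagents that add atoms: none
Why: Ring-closing metathesis of the 1,7-diene should close the six-membered ring as the trisubstituted cyclohexene with loss of ethene, the C4 stereocenter being carried through unchanged.

Step 4
Reactants: 4 (4R)-2,4-dimethylcyclohex-2-ene-1,4-diol
Product: 5 (4R)-4-hydroxy-2,4-dimethylcyclohex-2-en-1-one
Conditions: MnO2, CH2Cl2, rt
Reagents that add atoms: none
Why: Allylic oxidation with MnO2 should take only the secondary allylic alcohol, which converges both C1 epimers to one enone, while the tertiary alcohol cannot be oxidized.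

Step 5
Reactants: 6 bromoacetone
Product: 7 [(3-bromoprop-1-en-2-yl)oxy]triethylsilane
Conditions: Et3SiCl, LiN(SiMe3)2 (added to the ketone/silane mixture), THF, −78 °C
Reagents that add atoms: chlorotriethylsilane, CC[Si](Cl)(CC)CC
Why: Kinetic enolization of the α-bromoketone on the methyl side with in situ silylation (silyl enol ether formation) should give the 2-silyloxyallyl bromide, a reactive allylic electrophile that carries C1 and C2 of the hydrindane.

Step 6
Reactants: 5 (4R)-4-hydroxy-2,4-dimethylcyclohex-2-en-1-one; 7 [(3-bromoprop-1-en-2-yl)oxy]triethylsilane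
Product: 9 (2S,3S,4R)-3-ethenyl-4-hydroxy-2,4-dimethyl-2-{2-[(triethylsilyl)oxy]prop-2-en-1-yl}cyclohexan-1-one, via magnesium enolate 8 (not isolated)
Conditions: CH2=CHMgBr (2.3 equiv), THF, −78 to −20 °C; then 7, DMPU, −20 °C to rt; aq. NH4Cl
Reagents that add atoms: vinylmagnesium bromide, C=C[Mg]Br
Why: The first equivalent of the Grignard reagent turns the tertiary alcohol into its bromomagnesium alkoxide, the second vinyl group is delivered from magnesium bound to that alkoxide to the enone β-carbon (C3 of 5, later C3a) on the face of the oxygen, and the tetrasubstituted magnesium enolate 8 is then C-alkylated at C2 (later C7a) by the allylic bromide 7. The closest known reaction type is the three-component conjugate addition–enolate alkylation of cyclic enones, here run with the alkoxide-directed conjugate addition of Grignard reagents known for 4-oxido enones. No ring is closed in this step: the two bonds formed are the future C3–C3a and C1–C7a bonds, and the five-membered ring that contains them is closed in step 8. The C3a stereocenter is controlled by the C4 alkoxide (syn delivery), and the quaternary C7a stereocenter by the new vinyl group, the electrophile entering anti to it so that the C7a methyl group ends cis to the C4 oxygen and trans to the C3a hydrogen. The step needs 1,4- over 1,2-addition, which the intramolecular delivery from the alkoxide should secure, and C- over O-alkylation with trans facial selectivity, which the soft allylic bromide in the presence of DMPU and the adjacent vinyl substituent should secure.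

Step 7
Reactants: 9 (2S,3S,4R)-3-ethenyl-4-hydroxy-2,4-dimethyl-2-{2-[(triethylsilyl)oxy]prop-2-en-1-yl}cyclohexan-1-one
Product: 10 (2S,3S,4R)-3-ethenyl-2,4-dimethyl-4-[(triethylsilyl)oxy]-2-{2-[(triethylsilyl)oxy]prop-2-en-1-yl}cyclohexan-1-one
Conditions: Et3SiOTf, 2,6-lutidine, CH2Cl2, −78 °C; aq. NaHCO3
Reagents that add atoms: triethylsilyl trifluoromethanesulfonate, CC[Si](CC)(CC)OS(=O)(=O)C(F)(F)F
Why: Silylation with the silyl triflate should cap the hindered tertiary alcohol while the ring is still conformationally mobile, so that it cannot quench the enolate of step 12.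

Step 8
Reactants: 10 (2S,3S,4R)-3-ethenyl-2,4-dimethyl-4-[(triethylsilyl)oxy]-2-{2-[(triethylsilyl)oxy]prop-2-en-1-yl}cyclohexan-1-one
Product: 11 (3aS,4R,7aS)-4,7a-dimethyl-2,4-bis[(triethylsilyl)oxy]-1,3a,4,5,6,7a-hexahydro-7H-inden-7-one
Conditions: second-generation Hoveyda–Grubbs catalyst RuCl2(H2IMes)(=CH-C6H4-2-OiPr) (10 mol%), toluene, 80 °C
Reagents that add atoms: none
Why: Ring-closing metathesis between the vinyl group and the silyl enol ether alkene, both equatorial and trans on the chair, should close the trans-fused cyclopentene and leave the enol ether double bond fixed between C2 and C3.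

Step 9
Reactants: 12 3-methylbutan-2-one
Product: 13 trimethyl[(3-methylbut-2-en-2-yl)oxy]silane
Conditions: Me3SiI, (Me3Si)2NH, CH2Cl2, −20 °C to rt; aq. NaHCO3
Reagents that add atoms: iodotrimethylsilane, C[Si](C)(C)I
Why: Silylation under equilibrating conditions (thermodynamic silyl enol ether formation) should give the more substituted enol ether.

Step 10
Reactants: 13 trimethyl[(3-methylbut-2-en-2-yl)oxy]silane; 14 acrolein
Product: 15 4,4-dimethyl-5-oxohexanal
Conditions: pyrrolidinium trifluoroacetate (20 mol%), CH2Cl2/iPrOH, −20 °C; aqueous work-up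
Reagents that add atoms: none
Why: Iminium-catalysed Mukaiyama–Michael addition of the tetrasubstituted enol silane to acrolein should form the quaternary gem-dimethyl carbon by 1,4-addition.

Step 11
Reactants: 15 4,4-dimethyl-5-oxohexanal
Product: 16 4,4-dimethyl-2-methylidene-5-oxohexanal
Conditions: aq. CH2O, pyrrolidine (10 mol%), EtCO2H (10 mol%), iPrOH, 45 °C
Reagents that add atoms: formaldehyde, C=O
Why: Amine-catalysed α-methylenation of the aldehyde (Mannich condensation with formaldehyde followed by elimination) should give the 2-substituted acrolein, the hindered methyl ketone reacting much more slowly.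

Step 12
Reactants: 11 (3aS,4R,7aS)-4,7a-dimethyl-2,4-bis[(triethylsilyl)oxy]-1,3a,4,5,6,7a-hexahydro-7H-inden-7-one; 16 4,4-dimethyl-2-methylidene-5-oxohexanal
Product: 18 (3R,3aS,4R,7aS)-3-[(1R)-1-hydroxy-4,4-dimethyl-2-methylidene-5-oxohexyl]-4,7a-dimethyl-4-[(triethylsilyl)oxy]octahydro-1H-indene-2,7-dione, via silyl aldol 17 (not isolated)
Conditions: Bu4N[Ph3SiF2] (10 mol%), THF, −78 °C; then AcOH/THF/H2O, 0 °C
Reagents that add atoms: none
Why: Fluoride-catalysed Mukaiyama aldol addition generates the enolate only at C3, the aldehyde should approach from the α face opposite to the C4 silyloxy and C7a methyl groups, and the open transition state of the ammonium enolate should give the syn (C3/C1') aldol; the secondary silyl ether formed by silyl transfer is cleaved by the mild acid while the tertiary one should survive.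

Step 13
Reactants: 18 (3R,3aS,4R,7aS)-3-[(1R)-1-hydroxy-4,4-dimethyl-2-methylidene-5-oxohexyl]-4,7a-dimethyl-4-[(triethylsilyl)oxy]octahydro-1H-indene-2,7-dione
Product: 20 (2R,3S,3aS,4R,7aS)-2-hydroxy-3-[(1R)-1-hydroxy-4,4-dimethyl-2-methylidene-5-oxohexyl]-4,7a-dimethyl-4-[(triethylsilyl)oxy]octahydro-7H-inden-7-one, via boron chelate 19 (not isolated)
Conditions: Et2BOMe, THF/MeOH, −78 °C; NaBH4; then MeOH (evaporation)
Reagents that add atoms: methoxydiethylborane, CCB(CC)OC
Why: Narasaka–Prasad reduction, in which hydride adds to the boron-chelated β-hydroxy ketone from outside the chelate to give the 1,3-syn diol (C2–OH cis to the side chain), and the two hindered unchelated ketones should not react at this temperature.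

Step 14
Reactants: 20 (2R,3S,3aS,4R,7aS)-2-hydroxy-3-[(1R)-1-hydroxy-4,4-dimethyl-2-methylidene-5-oxohexyl]-4,7a-dimethyl-4-[(triethylsilyl)oxy]octahydro-7H-inden-7-one
Product: 21 (2R,3S,3aS,4R,7aS)-3-{(R)-[(2S)-2-(2,2-dimethyl-3-oxobutyl)oxiran-2-yl](hydroxy)methyl}-2-hydroxy-4,7a-dimethyl-4-[(triethylsilyl)oxy]octahydro-7H-inden-7-one
Conditions: VO(acac)2 (5 mol%), t-BuOOH, CH2Cl2, 0 °C
Reagents that add atoms: tert-butyl hydroperoxide, CC(C)(C)OO
Why: Hydroxyl-directed epoxidation of the 2-substituted allylic alcohol through the vanadate ester should give the erythro epoxy alcohol (1,2-allylic strain control), which sets C1''.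

Step 15
Reactants: 21 epoxy diol
Product: 22 acetonide of 21 (2,2-dimethyl-1,3-dioxane across the C2 and C1' oxygens)
Conditions: 2-methoxypropene, PPTS (cat.), CH2Cl2, 0 °C
Reagents that add atoms: 2-methoxypropene, C=C(C)OC
Why: Acid-catalysed acetonide formation on the syn 1,3-diol masks both secondary hydroxyl groups so that they cannot open the epoxide in step 16, and the catalyst should be mild enough for the epoxide.

Step 16
Reactants: 22 epoxy ketone acetonide
Product: 23 ring A ketone acetonide [(1R)-1-hydroxy-3,3-dimethyl-4-oxocyclohexyl at C1']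
Conditions: KN(SiMe3)2 (2.2 equiv), THF, −78 to 0 °C; aq. NH4Cl
Reagents that add atoms: none
Why: The potassium enolate of the methyl ketone (its only enolizable position) should open the 2,2-disubstituted epoxide at the unsubstituted CH2 carbon (intramolecular enolate alkylation, six-membered closure because the other epoxide carbon is fully substituted), which closes ring A and releases the tertiary C1'' hydroxyl with retention, the C7 ketone enolate being a spectator.

Step 17
Reactants: 23 ring A ketone acetonide
Product: 24 bis(enol triflate) of 23 (C7=C6 and C4''=C5'')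
Conditions: KN(SiMe3)2 (3.3 equiv), PhNTf2 (2.3 equiv), THF, −78 °C; aq. NH4Cl
Reagents that add atoms: N-phenylbis(trifluoromethanesulfonimide), O=S(=O)(N(c1ccccc1)S(=O)(=O)C(F)(F)F)C(F)(F)F
Why: O-Triflation of the two potassium enolates, each ketone having only one enolizable α-position (C6 and C5''), should give the bis(enol triflate), the hindered tertiary alkoxide not being expected to be sulfonylated at this temperature.

Step 18
Reactants: 24 bis(enol triflate)
Product: 25 bis(alkenyl bromide) (7-bromo-6-ene and 4''-bromo-4''-ene)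
Conditions: Ni(OAc)2·4H2O (10 mol%), 1,5-cyclooctadiene, Zn (20 mol%), LiBr, DMA/THF, rt
Reagents that add atoms: lithium bromide, [Li+].[Br-]
Why: Nickel-catalysed halogen exchange of enol triflates (oxidative addition to zerovalent nickel, triflate–bromide exchange, reductive elimination) should convert both enol triflates into alkenyl bromides.

Step 19
Reactants: 25 bis(alkenyl bromide)
Product: 26 (7S,4''S)-dibromide, still carrying the acetonide and the C4 triethylsilyl ether
Conditions: Mn(dpm)3 (10 mol%), PhSiH3, t-BuOOH, iPrOH, rt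
Reagents that add atoms: none
Why: Metal hydride hydrogen atom transfer hydrogenation, in which the first hydrogen atom adds to the unsubstituted alkene carbon to give the α-bromoalkyl radical and the second should be delivered axially, anti to the axial methyl group on the neighbouring quaternary carbon (C7a or C3''), leaving each bromine equatorial without hydrogenolysis of the C–Br bonds.

Step 20
Reactants: 26 protected dibromide
Product: 27 target tetraol CNP0144982.1
Conditions: 1 M aq. HCl, THF/MeOH, 0 °C to rt
Reagents that add atoms: none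
Why: Acid hydrolysis should cleave the triethylsilyl ether and the acetonide to release the tetraol, the neopentyl secondary bromides being inert to these conditions.

**Compound list**

1 | (R)-linalool, (3R)-3,7-dimethylocta-1,6-dien-3-ol | C=C[C@](C)(O)CCC=C(C)C | starting material
2 | (3R)-5-(3,3-dimethyloxiran-2-yl)-3-methylpent-1-en-3-ol (both epoxide epimers) | C=C[C@](C)(O)CCC1OC1(C)C | intermediate
3 | (6R)-2,6-dimethylocta-1,7-diene-3,6-diol (both C3 epimers) | C=C[C@](C)(O)CCC(O)C(C)=C | intermediate
4 | (4R)-2,4-dimethylcyclohex-2-ene-1,4-diol (both C1 epimers) | CC1=C[C@](C)(O)CCC1O | intermediate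
5 | (4R)-4-hydroxy-2,4-dimethylcyclohex-2-en-1-one | CC1=C[C@](C)(O)CCC1=O | intermediate
6 | bromoacetone (1-bromopropan-2-one) | CC(=O)CBr | starting material
7 | [(3-bromoprop-1-en-2-yl)oxy]triethylsilane | C=C(CBr)O[Si](CC)(CC)CC | intermediate
8 | bis(bromomagnesium) (3S,4R)-3-ethenyl-2,4-dimethylcyclohex-1-ene-1,4-diolate (vinyl syn to the C4 oxygen) | C=C[C@@H]1[C@](C)(O[Mg]Br)CCC(O[Mg]Br)=C1C | intermediate
9 | (2S,3S,4R)-3-ethenyl-4-hydroxy-2,4-dimethyl-2-{2-[(triethylsilyl)oxy]prop-2-en-1-yl}cyclohexan-1-one | C=C(O[Si](CC)(CC)CC)C[C@]1(C)C(=O)CC[C@@](C)(O)[C@H]1C=C | intermediate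
10 | (2S,3S,4R)-3-ethenyl-2,4-dimethyl-4-[(triethylsilyl)oxy]-2-{2-[(triethylsilyl)oxy]prop-2-en-1-yl}cyclohexan-1-one | C=C(O[Si](CC)(CC)CC)C[C@]1(C)C(=O)CC[C@@](C)(O[Si](CC)(CC)CC)[C@H]1C=C | intermediate
11 | (3aS,4R,7aS)-4,7a-dimethyl-2,4-bis[(triethylsilyl)oxy]-1,3a,4,5,6,7a-hexahydro-7H-inden-7-one (trans-fused) | C1=C(O[Si](CC)(CC)CC)C[C@]2(C)C(=O)CC[C@@](C)(O[Si](CC)(CC)CC)[C@@H]12 | intermediate
12 | 3-methylbutan-2-one | CC(=O)C(C)C | starting material
13 | trimethyl[(3-methylbut-2-en-2-yl)oxy]silane | CC(O[Si](C)(C)C)=C(C)C | intermediate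
14 | acrolein (prop-2-enal) | C=CC=O | starting material
15 | 4,4-dimethyl-5-oxohexanal | CC(=O)C(C)(C)CCC=O | intermediate
16 | 4,4-dimethyl-2-methylidene-5-oxohexanal | CC(=O)C(C)(C)CC(=C)C=O | intermediate
17 | (3R,3aS,4R,7aS)-3-{(1R)-4,4-dimethyl-2-methylidene-5-oxo-1-[(triethylsilyl)oxy]hexyl}-4,7a-dimethyl-4-[(triethylsilyl)oxy]octahydro-1H-indene-2,7-dione | CC(=O)C(C)(C)CC(=C)[C@H](O[Si](CC)(CC)CC)[C@@H]1C(=O)C[C@]2(C)C(=O)CC[C@@](C)(O[Si](CC)(CC)CC)[C@@H]12 | intermediate
18 | (3R,3aS,4R,7aS)-3-[(1R)-1-hydroxy-4,4-dimethyl-2-methylidene-5-oxohexyl]-4,7a-dimethyl-4-[(triethylsilyl)oxy]octahydro-1H-indene-2,7-dione | CC(=O)C(C)(C)CC(=C)[C@H](O)[C@@H]1C(=O)C[C@]2(C)C(=O)CC[C@@](C)(O[Si](CC)(CC)CC)[C@@H]12 | intermediate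
19 | diethylborinate of 18 at the C1' oxygen (boron chelated to the C2 ketone) | CCB(CC)O[C@@H](C(=C)CC(C)(C)C(C)=O)[C@@H]1C(=O)C[C@]2(C)C(=O)CC[C@@](C)(O[Si](CC)(CC)CC)[C@@H]12 | intermediate
20 | (2R,3S,3aS,4R,7aS)-2-hydroxy-3-[(1R)-1-hydroxy-4,4-dimethyl-2-methylidene-5-oxohexyl]-4,7a-dimethyl-4-[(triethylsilyl)oxy]octahydro-7H-inden-7-one | CC(=O)C(C)(C)CC(=C)[C@H](O)[C@@H]1[C@H](O)C[C@]2(C)C(=O)CC[C@@](C)(O[Si](CC)(CC)CC)[C@@H]12 | intermediate
21 | (2R,3S,3aS,4R,7aS)-3-{(R)-[(2S)-2-(2,2-dimethyl-3-oxobutyl)oxiran-2-yl](hydroxy)methyl}-2-hydroxy-4,7a-dimethyl-4-[(triethylsilyl)oxy]octahydro-7H-inden-7-one | CC(=O)C(C)(C)C[C@@]1(OC1)[C@H](O)[C@@H]2[C@H](O)C[C@]3(C)C(=O)CC[C@@](C)(O[Si](CC)(CC)CC)[C@@H]23 | intermediate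
22 | acetonide of 21: 2,2-dimethyl-1,3-dioxane across the C2 and C1' oxygens, all stereocenters as in 21 | CC(=O)C(C)(C)C[C@@]1(OC1)[C@@H]2OC(C)(C)O[C@@H]3C[C@]4(C)C(=O)CC[C@@](C)(O[Si](CC)(CC)CC)[C@H]4[C@H]23 | intermediate
23 | ring A ketone: as 22 but with a (1R)-1-hydroxy-3,3-dimethyl-4-oxocyclohexyl group on C1' in place of the epoxide and oxobutyl chain | CC1(C)C[C@@](O)([C@@H]2OC(C)(C)O[C@@H]3C[C@]4(C)C(=O)CC[C@@](C)(O[Si](CC)(CC)CC)[C@H]4[C@H]23)CCC1=O | intermediate
24 | bis(enol triflate) of 23: C7=C6 enol triflate in the hydrindane and C4''=C5'' enol triflate in ring A | CC1(C)C[C@@](O)([C@@H]2OC(C)(C)O[C@@H]3C[C@]4(C)C(OS(=O)(=O)C(F)(F)F)=CC[C@@](C)(O[Si](CC)(CC)CC)[C@H]4[C@H]23)CC=C1OS(=O)(=O)C(F)(F)F | intermediate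
25 | bis(alkenyl bromide): 7-bromo-6-ene in the hydrindane and (1R)-4-bromo-1-hydroxy-5,5-dimethylcyclohex-3-en-1-yl as ring A | CC1(C)C[C@@](O)([C@@H]2OC(C)(C)O[C@@H]3C[C@]4(C)C(Br)=CC[C@@](C)(O[Si](CC)(CC)CC)[C@H]4[C@H]23)CC=C1Br | intermediate
26 | acetonide (C2/C1' oxygens) and C4 triethylsilyl ether of the target, with (7S)-bromide and (1R,4S)-4-bromo-1-hydroxy-3,3-dimethylcyclohexyl ring A | CC1(C)C[C@@](O)([C@@H]2OC(C)(C)O[C@@H]3C[C@]4(C)[C@@H](Br)CC[C@@](C)(O[Si](CC)(CC)CC)[C@H]4[C@H]23)CC[C@@H]1Br | intermediate
27 | CNP0144982.1: (1R,4S)-4-bromo-1-{(R)-[(2R,3S,3aS,4R,7S,7aS)-7-bromo-2,4-dihydroxy-4,7a-dimethyloctahydro-1H-inden-3-yl](hydroxy)methyl}-3,3-dimethylcyclohexan-1-ol (route numbering) | CC1(C)C[C@@](O)([C@H](O)[C@@H]2[C@H](O)C[C@]3(C)[C@@H](Br)CC[C@@](C)(O)[C@@H]23)CC[C@@H]1Br | target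

**Count and risks**

Total step count: 20. Longest linear sequence: 16 steps (steps 1–4, 6–8, 12–20).

Steps most likely to fail:

1. Step 6. What may go wrong: competing 1,2-addition to the carbonyl group, sluggish or O-selective alkylation of the magnesium enolate, and erosion of the trans facial selectivity at the quaternary centre. Fallback (the two bond formations are separated and the enolate is regenerated regiospecifically): from 5, the directed conjugate addition is run alone and quenched with a proton source to give ketone F1. Silylation under equilibrating conditions (Et3SiOTf, Et3N) should give the more substituted silyl enol ether with the tertiary alcohol silylated at the same time, bis(silyl) compound F2. Anhydrous fluoride (Bu4N[Ph3SiF2]) then liberates the tetrasubstituted enolate, which is alkylated by 7 anti to the vinyl group, and the route is rejoined at 10.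

2. Step 16. What may go wrong: O-alkylation of the enolate, attack at the fully substituted epoxide carbon, or base-induced isomerization of the epoxide instead of the six-membered C-alkylation. Fallback (aldol condensation in place of epoxide opening): from 20, acetonide formation (2-methoxypropene, PPTS) gives alkene F3. Dihydroxylation with OsO4 and N-methylmorpholine N-oxide, anti to the allylic oxygen, should give diol F4. Oxidation of the primary alcohol (TEMPO, PhI(OAc)2) gives α-hydroxy aldehyde F5. Intramolecular aldol condensation with the methyl ketone (piperidine, AcOH) gives cyclohexenone F6, and hydrogenation of the enone double bond (H2, Pd/C) returns to 23.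

3. Step 19. What may go wrong: loss of bromine by reduction or fragmentation of the radical intermediates, and insufficient facial selectivity of the second hydrogen atom transfer at either centre. Fallback (substitution with inversion in place of radical hydrogenation): from 23, reduction of both ketones with LiBH(s-Bu)3 from the equatorial direction should give the diaxial diol F7. An Appel reaction (CBr4, P(n-C8H17)3, toluene, 70 °C) then replaces both secondary hydroxyl groups by bromide with inversion, and the route is rejoined at 26.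

Further compounds
F1 | step 6 | (3S,4R)-3-ethenyl-4-hydroxy-2,4-dimethylcyclohexan-1-one (C2 epimers) | CC1C(=O)CC[C@@](C)(O)[C@H]1C=C
F2 | step 6 | triethyl{[(3S,4R)-3-ethenyl-2,4-dimethyl-4-(triethylsilyloxy)cyclohex-1-en-1-yl]oxy}silane | CC1=C(O[Si](CC)(CC)CC)CC[C@@](C)(O[Si](CC)(CC)CC)[C@H]1C=C
F3 | step 16 | acetonide of 20 (2,2-dimethyl-1,3-dioxane across the C2 and C1' oxygens, methylidene group retained) | CC(=O)C(C)(C)CC(=C)[C@@H]1OC(C)(C)O[C@@H]2C[C@]3(C)C(=O)CC[C@@](C)(O[Si](CC)(CC)CC)[C@H]3[C@H]12
F4 | step 16 | diol from F3: tertiary C1'' hydroxyl and CH2OH in place of the methylidene group, C1''–O anti to C1'–O | CC(=O)C(C)(C)C[C@](O)(CO)[C@@H]1OC(C)(C)O[C@@H]2C[C@]3(C)C(=O)CC[C@@](C)(O[Si](CC)(CC)CC)[C@H]3[C@H]12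
F5 | step 16 | α-hydroxy aldehyde from F4 (CHO in place of CH2OH) | CC(=O)C(C)(C)C[C@](O)(C=O)[C@@H]1OC(C)(C)O[C@@H]2C[C@]3(C)C(=O)CC[C@@](C)(O[Si](CC)(CC)CC)[C@H]3[C@H]12
F6 | step 16 | cyclohexenone: as 23 but with a C5''=C6'' double bond conjugated to the C4'' ketone | CC1(C)C[C@@](O)([C@@H]2OC(C)(C)O[C@@H]3C[C@]4(C)C(=O)CC[C@@](C)(O[Si](CC)(CC)CC)[C@H]4[C@H]23)C=CC1=O
F7 | step 19 | diaxial diol: as 26 but with (7R)-hydroxyl and (4''R)-hydroxyl in place of the two bromides | CC1(C)C[C@@](O)([C@@H]2OC(C)(C)O[C@@H]3C[C@]4(C)[C@H](O)CC[C@@](C)(O[Si](CC)(CC)CC)[C@H]4[C@H]23)CC[C@H]1O
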